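(Readings and results are simulated with constants of no real substance; scatter was added.)

I decided to follow the fraction of target left, not the amount made. In blue the target read 34.0% at 6.00 h, 41.2% at 12.0 h and 23.9% at 40.0 h. In ochre it read 38.0% at 0.667 h and 3.3% at 4.00 h.

| flask | starting material | protic impurity | temperature | remark | time |
|---|---|---|---|---|---|
| blue | 0.025 M | 0.010 M | 55 °C | run made earlier |  |
| ochre | 0.10 M | 0.010 M | 85 °C | run made earlier |  |
| dawn | 0.050 M | 0.0100 M | 60 °C |  | 30 h |
| dusk | 0.050 M | 0.0100 M | 85 °C |  | 30 h |
| winter | 0.050 M | 0.0100 M | 110 °C |  | 30 h |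
| spring | 0.050 M | 0.0100 M |  | at 60 °C until 6.0 h, from then on at 110 °C | 30 h |

| run | time / h | target / % | starting material / % |
|---|---|---|---|
| blue | 6.00 | 34.0 | 37.7 |
| blue | 12.0 | 41.2 | 17.1 |
| blue | 20.0 | 37.1 | 7.1 |
| blue | 25.0 | 36.1 | 4.8 |
| blue | 30.0 | 31.7 | 0.5 |
| blue | 40.0 | 23.9 | 2.8 |
| ochre | 0.667 | 38.0 | 21.4 |
| ochre | 2.50 | 7.2 | 4.0 |
| ochre | 4.00 | 3.3 | 0 |
| ochre | 6.00 | 0 | 1.6 |
| ochre | 8.00 | 0 | 0 |
| ochre | 12.0 | 0 | 0.9 |

(readings scatter by 1 percentage point)

- the numbers in the tables scatter by 1 percentage point (one standard deviation)

- the flask that comes out highest in amount of target, in percent of the starting material charged, or "all alike" when all lie within 1.5 percentage points (dawn / dusk / winter / spring / all alike)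
- target at the end, in percent of the starting material charged, dawn
- target at the end, in percent of the starting material charged, dusk
- target at the end, in percent of the starting material charged, winter
- target at the end, in percent of the starting material charged, spring

Late in a run the target mostly decays. So I defined a survival constant k, the first-order rate constant of the tail: the fraction of target living through a time t is exp(−kt). Blue's target fell from 37.1% at 20.0 h to 23.9% at 40.0 h, which reads as 0.0220 h⁻¹ at 55 °C. Ochre's target fell from 38.0% at 0.667 h to 7.2% at 2.50 h, which reads as 0.908 h⁻¹ at 85 °C. I took ln k as a straight line in temperature. That gave dawn, at 60 °C, a survival constant of 0.0409 h⁻¹. Dawn's survival over 30 h is then 29.3%.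

Running a tail back to zero time gives an intercept, the target a flask behaves as if it had made at once. Blue's tail gave 57.6%, so my first way put dawn at 16.9%. Ochre's tail gave 69.6%, so my second way put dawn at 20.4%. Both ways share the survival, so they check the intercept and nothing else. They parted by 3.5 percentage points. I judged that ochre's way cheats. Its tail begins with a reading of 21.4% of starting material, more than the 7.1% at the start of blue's tail, so I took it that ochre's tail still held more target being made. I held to blue's way for dawn.

Dusk's 30 h is 39.3 half-lives of target at ochre's constant. Winter and spring spend at least 24.0 h at 110 °C, hotter than ochre. I assumed the constant there is no smaller than ochre's, and at ochre's constant that time makes 31.4 half-lives. So I expected hardly any target in dusk, winter and spring, and dawn highest.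

The forecast named dawn, with 17% for dawn (range 11% to 24%) and 0%, 0% and 0% for dusk, winter and spring, since “the target is gone by 30 h”.

The flasks gave 17.6% in dawn, and 0%, 0% and 0% in dusk, winter and spring, with dawn highest.

    starting material ⇌ target + released group (K = 1.50 M, k = 0.180 h⁻¹, Ea = 105 kJ mol⁻¹, ΔH = −64.0 kJ mol⁻¹)
    target → over-reaction product (k = 0.0630 h⁻¹, Ea = 123 kJ mol⁻¹)
    starting material + protic impurity → quenched substrate (k = 17.0 L mol⁻¹ h⁻¹, Ea = 77.0 kJ mol⁻¹)
    (constants at 60 °C)

Dividing dawn's 17.6% by my survival gave an intercept of 60.1%, beside blue's 57.6%. I then carried the constant to a neighbour: dawn read at 3.0 d, with charge and temperature unchanged. From 30 h to that reading the survival is 18.0%, so I reckoned 3.17% of target. That flask held 1.40% of target, less than I reckoned, beside 78.9% of over-reaction product.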